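**Assumptions:** The enol in the target SMILES is the usual fast keto–enol tautomer of the 1,3-diketone, and the route delivers that equilibrium form. (R)-3-Methylglutaric acid monomethyl ester is taken as a catalogue chiral building block (otherwise one step from 3-methylglutaric anhydride by alkaloid-mediated methanolysis).

## Retrosynthetic overview

1. Target ⇒ aryl-ether aldehyde 18 + "half-curcumin" 21 by a boron-templated (Pabon-type) aldol condensation; the curcuminoid is assembled last, and both arenes are bought (vanillin, 4-hydroxybenzaldehyde).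
2. 18 ⇒ vanillin + diene monoepoxide 16 by the key step: Pd(0)-catalysed cis-1,4 hydroxy-aryloxylation. One operation makes the C–OAr bond, unveils the allylic OH and fixes their cis relationship, replacing the usual Mitsunobu/SN2 etherification of a preformed diol.
3. 16 ⇒ (+)-α-turmerone 14 by site- and face-selective epoxidation of the trisubstituted diene terminus.
4. 14 ⇒ 4-substituted cyclohexenone 6 (kinetic dienyl triflate, Negishi methylation, ester → enone through a Weinreb amide).
5. 6 ⇒ aldehyde 3 + methyl vinyl ketone by an organocatalytic Michael/aldol (Robinson-type) annulation. The cyclohexene is the only ring built, and it is built first.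

## Route

**Step 1**
Reactants: 1, (R)-3-methylglutaric acid monomethyl ester
Product: 2, methyl (3R)-5-hydroxy-3-methylpentanoate
Conditions: BH3·SMe2 (1.1 equiv), THF, −10 → 20 °C; MeOH quench, no acid
Reagents that add atoms: none
Why: Chemoselective borane reduction of a carboxylic acid in the presence of an ester; the stereocentre is not touched.

**Step 2**
Reactants: 2, methyl (3R)-5-hydroxy-3-methylpentanoate
Product: 3, methyl (3R)-3-methyl-5-oxopentanoate
Conditions: TEMPO (10 mol%), PhI(OAc)2, CH2Cl2, rt (crude 2 used at once to outrun lactonisation)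
Reagents that add atoms: none
Why: TEMPO/BAIB oxidation of a primary alcohol stops cleanly at the aldehyde and does not affect the ester.

**Step 3**
Reactants: 3, methyl (3R)-3-methyl-5-oxopentanoate; 4, methyl vinyl ketone
Product: 5, methyl (3S,4R)-4-formyl-3-methyl-7-oxooctanoate
Conditions: (R)-α,α-diphenylprolinol methyl ether (5 mol%), ethyl 3,4-dihydroxybenzoate (20 mol%), 4 (1.5 equiv), neat, 4 °C, 36 h
Reagents that add atoms: methyl vinyl ketone (4), C=CC(C)=O
Why: Enamine-catalysed asymmetric Michael addition; the CPh2OMe group of the (R)-catalyst blocks one face of the E-enamine so the enone adds to the open Re face, setting C4 as R under catalyst control (this becomes the ring carbon that carries the side chain).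

**Step 4**
Reactants: 5, methyl (3S,4R)-4-formyl-3-methyl-7-oxooctanoate
Product: 6, methyl (3S)-3-[(1R)-4-oxocyclohex-2-en-1-yl]butanoate
Conditions: NaOMe (0.3 equiv), MeOH, 0 °C → rt
Reagents that add atoms: none
Why: Intramolecular aldol condensation (second half of a Robinson annulation) of the methyl ketone onto the aldehyde; methoxide in methanol makes ester exchange degenerate, and ring closure is faster than epimerisation of the α-branched aldehyde.

**Step 5**
Reactants: 6, methyl (3S)-3-[(1R)-4-oxocyclohex-2-en-1-yl]butanoate; 7, N-phenylbis(trifluoromethanesulfonimide)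
Product: 8, methyl (3S)-3-[(1R)-4-(trifluoromethylsulfonyloxy)cyclohexa-2,4-dien-1-yl]butanoate
Conditions: LDA (1.05 equiv), THF, −78 °C (6 added to base); then 7, −78 → 0 °C
Reagents that add atoms: PhNTf2 (7), O=S(=O)(N(c1ccccc1)S(=O)(=O)C(F)(F)F)C(F)(F)F
Why: Kinetic α′-deprotonation of the cyclohexenone gives the cross-conjugated enolate, trapped as the 2-triflyloxy-1,3-diene; the γ-hydrogen (ring stereocentre) and the much less acidic ester α-hydrogens are not removed.

**Step 6**
Reactants: 8, the dienyl triflate; 9, methylzinc chloride
Product: 10, methyl (3S)-3-[(1R)-4-methylcyclohexa-2,4-dien-1-yl]butanoate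
Conditions: Pd(PPh3)4 (5 mol%), 9 (1.5 equiv), THF, rt
Reagents that add atoms: MeZnCl (9), C[Zn]Cl
Why: Negishi cross-coupling of an alkenyl triflate installs the ring methyl and fixes the 1,3-diene regiochemistry (no dehydration mixtures); organozinc reagents tolerate the ester.

**Step 7**
Reactants: 10, the diene ester; 11, N,O-dimethylhydroxylamine hydrochloride
Product: 12, (3S)-N-methoxy-N-methyl-3-[(1R)-4-methylcyclohexa-2,4-dien-1-yl]butanamide
Conditions: 11 (1.5 equiv), iPrMgCl (3.0 equiv), THF, −20 °C
Reagents that add atoms: MeNH(OMe)·HCl (11), CNOC.Cl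
Why: Direct ester-to-Weinreb-amide aminolysis by the magnesium amide; the diene and both stereocentres are inert to these conditions.

**Step 8**
Reactants: 12, the Weinreb amide; 13, 2-methylprop-1-enylmagnesium bromide
Product: 14, (+)-α-turmerone, (6S)-2-methyl-6-[(1R)-4-methylcyclohexa-2,4-dien-1-yl]hept-2-en-4-one
Conditions: 13 (1.5 equiv), THF, 0 °C; cold aq. NH4Cl; product kept under argon
Reagents that add atoms: 2-methylprop-1-enylmagnesium bromide (13), CC(C)=C[Mg]Br
Why: Weinreb ketone synthesis; the chelated tetrahedral intermediate prevents over-addition and releases the β,β-dimethyl enone on work-up.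

**Step 9**
Reactants: 14, α-turmerone; 15, mCPBA
Product: 16, (6S)-2-methyl-6-[(1R,4R,6S)-1-methyl-7-oxabicyclo[4.1.0]hept-2-en-4-yl]hept-2-en-4-one (epoxide on the ring face opposite the side chain)
Conditions: 15 (1.0 equiv), solid NaHCO3 (3 equiv), CH2Cl2, −30 → −10 °C; cold Na2S2O3/NaHCO3 wash; used crude
Reagents that add atoms: mCPBA (15), OOC(=O)c1cccc(Cl)c1
Why: Prilezhaev epoxidation picks the most electron-rich, trisubstituted diene terminus (the disubstituted ring alkene and the enone are slower) and attacks anti to the ring substituent, setting both epoxide centres relative to the existing ring stereocentre.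

**Step 10 (key step)**
Reactants: 16, the vinyl epoxide; 17, vanillin
Product: 18, 4-{[(1R,4S,6R)-4-hydroxy-3-methyl-6-[(2S)-6-methyl-4-oxohept-5-en-2-yl]cyclohex-2-en-1-yl]oxy}-3-methoxybenzaldehyde
Conditions: Pd2(dba)3·CHCl3 (2.5 mol%), PPh3 (12 mol%), 17 (1.3 equiv), THF, 0 °C → rt; 16 added slowly
Reagents that add atoms: vanillin (17), COc1cc(C=O)ccc1O
Why: Tsuji–Trost opening of a diene monoepoxide: Pd(0) ionises the allylic C–O bond anti to oxygen, the resulting alkoxide deprotonates vanillin, and the phenoxide attacks the distal secondary allyl terminus anti to Pd, so double inversion gives the cis-1,4 aryloxy alcohol (trans to the side chain) with the carbinol centre retained from the epoxide; reversible ionisation of any tertiary 1,2-adduct funnels material to the 1,4-product.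

**Step 11 (side branch)**
Reactants: 19, acetylacetone; 20, 4-hydroxybenzaldehyde
Product: 21, (E)-6-(4-hydroxyphenyl)hex-5-ene-2,4-dione (half-curcumin; exists largely as its enol)
Conditions: 19 (3 equiv), B2O3, B(OnBu)3, nBuNH2 (cat.), EtOAc, 70 °C; then 0.4 M HCl, 60 °C
Reagents that add atoms: acetylacetone (19), CC(=O)CC(C)=O; 4-hydroxybenzaldehyde (20), O=Cc1ccc(O)cc1
Why: Pabon boron-chelate aldol condensation; chelation blocks the central carbon (no Knoevenagel) and excess acetylacetone favours mono-condensation, giving the E-alkene.

**Step 12**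
Reactants: 18, the aryl-ether aldehyde; 21, half-curcumin
Product: 22, demethoxybisabolocurcumin ether, (1E,4Z,6E)-5-hydroxy-7-(4-{[(1R,4S,6R)-4-hydroxy-3-methyl-6-[(2S)-6-methyl-4-oxohept-5-en-2-yl]cyclohex-2-en-1-yl]oxy}-3-methoxyphenyl)-1-(4-hydroxyphenyl)hepta-1,4,6-trien-3-one
Conditions: 21 (1.1 equiv), B2O3, EtOAc, 70 °C, 30 min; then 18, B(OnBu)3 (2 equiv), nBuNH2 (0.3 equiv, slow), 60–70 °C; then 0.2 M aq. HCl/EtOAc, rt, 1 h
Reagents that add atoms: none beyond reactant 21
Why: Pabon-type aldol condensation of the boron-activated acetyl methyl of 21 with the aryl aldehyde gives the E-enone; the unactivated side-chain enone does not compete, the allylic OH is only transiently borylated, and no stereocentre is enolisable.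

## Compound list

1 | (R)-3-methylglutaric acid monomethyl ester | OC(=O)C[C@@H](C)CC(=O)OC | starting material
2 | methyl (3R)-5-hydroxy-3-methylpentanoate | OCC[C@@H](C)CC(=O)OC | intermediate
3 | methyl (3R)-3-methyl-5-oxopentanoate | O=CC[C@@H](C)CC(=O)OC | intermediate
4 | methyl vinyl ketone | C=CC(C)=O | starting material
5 | methyl (3S,4R)-4-formyl-3-methyl-7-oxooctanoate | CC(=O)CC[C@@H](C=O)[C@@H](C)CC(=O)OC | intermediate
6 | methyl (3S)-3-[(1R)-4-oxocyclohex-2-en-1-yl]butanoate | O=C1CC[C@@H](C=C1)[C@@H](C)CC(=O)OC | intermediate
7 | N-phenylbis(trifluoromethanesulfonimide) | O=S(=O)(N(c1ccccc1)S(=O)(=O)C(F)(F)F)C(F)(F)F | starting material (reagent)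
8 | methyl (3S)-3-[(1R)-4-(trifluoromethylsulfonyloxy)cyclohexa-2,4-dien-1-yl]butanoate | O=S(=O)(OC1=CC[C@@H](C=C1)[C@@H](C)CC(=O)OC)C(F)(F)F | intermediate
9 | methylzinc chloride | C[Zn]Cl | starting material (reagent)
10 | methyl (3S)-3-[(1R)-4-methylcyclohexa-2,4-dien-1-yl]butanoate | CC1=CC[C@@H](C=C1)[C@@H](C)CC(=O)OC | intermediate
11 | N,O-dimethylhydroxylamine hydrochloride | CNOC.Cl | starting material (reagent)
12 | (3S)-N-methoxy-N-methyl-3-[(1R)-4-methylcyclohexa-2,4-dien-1-yl]butanamide | CC1=CC[C@@H](C=C1)[C@@H](C)CC(=O)N(C)OC | intermediate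
13 | 2-methylprop-1-enylmagnesium bromide | CC(C)=C[Mg]Br | starting material (reagent)
14 | (+)-α-turmerone, (6S)-2-methyl-6-[(1R)-4-methylcyclohexa-2,4-dien-1-yl]hept-2-en-4-one | CC1=CC[C@@H](C=C1)[C@@H](C)CC(=O)C=C(C)C | intermediate
15 | m-chloroperoxybenzoic acid | OOC(=O)c1cccc(Cl)c1 | starting material (reagent)
16 | (6S)-2-methyl-6-[(1R,4R,6S)-1-methyl-7-oxabicyclo[4.1.0]hept-2-en-4-yl]hept-2-en-4-one | C1=C[C@@]2(C)O[C@H]2C[C@@H]1[C@@H](C)CC(=O)C=C(C)C | intermediate
17 | vanillin | COc1cc(C=O)ccc1O | starting material
18 | 4-{[(1R,4S,6R)-4-hydroxy-3-methyl-6-[(2S)-6-methyl-4-oxohept-5-en-2-yl]cyclohex-2-en-1-yl]oxy}-3-methoxybenzaldehyde | COc1cc(C=O)ccc1O[C@H]1C=C(C)[C@@H](O)C[C@@H]1[C@@H](C)CC(=O)C=C(C)C | intermediate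
19 | acetylacetone | CC(=O)CC(C)=O | starting material
20 | 4-hydroxybenzaldehyde | O=Cc1ccc(O)cc1 | starting material
21 | (E)-6-(4-hydroxyphenyl)hex-5-ene-2,4-dione | CC(=O)CC(=O)/C=C/c1ccc(O)cc1 | intermediate
22 | demethoxybisabolocurcumin ether | COc1cc(/C=C/C(O)=C/C(=O)/C=C/c2ccc(O)cc2)ccc1O[C@H]1C=C(C)[C@@H](O)C[C@@H]1[C@@H](C)CC(=O)C=C(C)C | target

## Summary

Total step count: 12 (11 on the main line plus 1 side-branch step).
Longest linear sequence: 11 steps (Steps 1–10, then 12).

Three steps most likely to fail:

1. **Step 9, epoxidation.** Facial control is only 1,3-induction (I expect a modest anti preference, not a high one), and diene monoepoxides aromatise easily (here to ar-turmerone). Fallback: switch from substrate control to catalyst control with a chiral dioxirane (Shi-type ketone/Oxone, buffered), using whichever ketone enantiomer is matched. If the intrinsic bias turns out to be syn, use the NBS/H2O bromohydrin then K2CO3 closure, which delivers the epoxide on the face opposite to direct epoxidation.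

2. **Step 10, Pd-catalysed 1,4-hydroxy-aryloxylation.** Risks are 1,2- versus 1,4-attack, Pd-mediated isomerisation or aromatisation of the epoxide, and Pd having to sit syn to the side chain. Fallback: make the aryl C–O bond instead of the allylic one. Singlet-oxygen [4+2] on 14 (anti to the adjacent side chain), thiourea reduction to the cis-2-ene-1,4-diol, temporary mono-protection, then SNAr of the alkoxide on 4-fluoro-3-methoxybenzaldehyde; the carbinol C–O bond is never broken, so configuration is retained.

3. **Step 12, final condensation.** The allylic aryl ether/allylic alcohol must survive amine, boron reagents, heat and the acidic decomplexation, and the side-chain enone must stay passive. Fallback: invert the order. Pre-assemble the curcuminoid as its BF2 complex with the 4-hydroxyphenyl OH silyl-protected (from vanillin), use its free guaiacol OH as the nucleophile in the Step 10 Pd reaction with 16, then remove BF2 and silyl under near-neutral conditions (aq. MeOH/sodium oxalate; buffered fluoride).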